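**Retrosynthetic overview**
1. Numbering: ring A (cyclopentane) is C1 (methyl-bearing fusion carbon), C2, C3, C4 (isopropyl carbinol), C5 (fusion CH). Ring B (seven-membered) is C1, C5, C6 (aroyloxy carbon), C7=C8 (methyl on C8), C9 (acetoxy carbon), C10.
2. The strategy rests on one feature of ring B: the acetoxy carbon C9 is a secondary allylic carbinol bonded directly to C8, the methyl-bearing sp2 carbon of the Z ring alkene C7=C8. Cutting C8–C9 gives a C8 (Z)-alkenyl iodide and a C9 aldehyde on trans-related arms at C5 and C1 of ring A, to be rejoined by a chromium/nickel-mediated alkenyl addition.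
3. After ring closure only ester work remains: acetate on the new C9 hydroxyl, desilylation, then the silyl-protected 4-hydroxybenzoate on C6. The tertiary C4 hydroxyl stays free.
4. Before ring closure: the (Z)-iodoalkene comes from anti hydroalumination–iodination of a C6 propargylic alcohol, C4 from isopropyl addition to the ring ketone, and C5–C6 from an anti boron aldol with but-2-ynal. The quaternary C1 comes from asymmetric conjugate methylation of 3-allylcyclopent-2-enone, whose allyl group is the masked C10–C9 aldehyde.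
5. Order of rings: ring A is present in the first starting material, and ring B is closed in the key step.

Key step: step 10

Assumption: the sense of induction of the phosphoramidite in step 2 cannot be predicted safely for this enone, so the ligand antipode is fixed after a test run so that (R)-6 results; all later stereocentres are relayed from C1, and any residual minor enantiomer is to be removed by recrystallisation of diol 12 or 14.

Step 1
Reactants: 1 3-ethoxycyclopent-2-en-1-one; 2 allylmagnesium bromide
Product: 4 3-allylcyclopent-2-en-1-one, via 1-allyl-3-ethoxycyclopent-2-en-1-ol 3 (not isolated)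
Conditions: 2 (1.2 equiv), THF, 0 °C; then 1 M aq. HCl, 0 °C, short contact
Reagents that add atoms: none
Why: Stork–Danheiser enone synthesis, in which 1,2-addition of the Grignard reagent to the vinylogous ester and acid-induced loss of ethanol from the tertiary allylic alcohol transpose the carbonyl group, while the cold and brief acid contact keeps the skipped diene from slipping into conjugation; no stereocentre is formed.

Step 2
Reactants: 4 3-allylcyclopent-2-en-1-one
Product: 6 [(3R)-3-allyl-3-methylcyclopent-1-en-1-yl]oxy(trimethyl)silane, via dimethylaluminium enolate 5 (not isolated)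
Conditions: Me3Al (1.5 equiv), copper thiophene-2-carboxylate Cu(O2CC4H3S) (5 mol %), chiral O,O'-(biphenyl-2,2'-diyl) N,N-bis[1-(2-naphthyl)ethyl]phosphoramidite (10 mol %), Et2O, −30 °C; then TMSOTf (2 equiv), −30 to 0 °C; cold aq. NaHCO3, pentane
Reagents that add atoms: trimethylaluminium C[Al](C)C; trimethylsilyl triflate C[Si](C)(C)OS(=O)(=O)C(F)(F)F
Why: Copper-catalysed asymmetric conjugate addition of a trialkylaluminium to a β-substituted cyclopentenone, in which the chiral phosphoramidite–copper complex selects the enone face and so sets the quaternary C1 as (R), and silylation of the aluminium enolate, itself too sluggish for a clean aldol addition, stores the C4–C5 enolate regiochemistry in an isolable form.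

Step 3
Reactants: 7 but-2-yn-1-ol
Product: 8 but-2-ynal
Conditions: activated MnO2 (15 equiv), CH2Cl2, rt; filtered, dried over 4 Å molecular sieves, used as a titrated solution
Reagents that add atoms: none
Why: Heterogeneous MnO2 oxidation of a propargylic alcohol stops cleanly at the aldehyde, and simple filtration hands on the volatile ynal in solution without distillation; no stereocentre is involved.

Step 4
Reactants: 6 [(3R)-3-allyl-3-methylcyclopent-1-en-1-yl]oxy(trimethyl)silane; 8 but-2-ynal
Product: 11 (2S,3R)-3-allyl-2-[(1R)-1-hydroxybut-2-yn-1-yl]-3-methylcyclopentan-1-one, via dibutylboron enolate 9 (not isolated), via dibutylboron aldolate 10 (not isolated)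
Conditions: Bu2BOTf (1.05 equiv), CH2Cl2, 0 °C to rt, TMSOTf removed in vacuo; 8 (1.5 equiv), CH2Cl2, −78 °C; then pH 7 phosphate buffer, MeOH, 30% H2O2, 0 °C
Reagents that add atoms: none
Why: Silicon-to-boron exchange passes on the regiodefined C4–C5 enolate, and the boron aldol addition runs through a tight closed six-membered chair transition state in which the ring-locked (E)-enolate gives the anti C5/C6 pair while the aldehyde is taken up on the enolate face that carries the C1 methyl, anti to the larger allyl group, which sets C5 as (S) and C6 as (R).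

Step 5
Reactants: 11 (2S,3R)-3-allyl-2-[(1R)-1-hydroxybut-2-yn-1-yl]-3-methylcyclopentan-1-one
Product: 12 (1R,2S,3R)-3-allyl-2-[(1R)-1-hydroxybut-2-yn-1-yl]-3-methyl-1-(propan-2-yl)cyclopentan-1-ol
Conditions: LaCl3·2LiCl (1.2 equiv), THF; iPrMgCl (3.5 equiv), −40 to 0 °C; aq. NH4Cl
Reagents that add atoms: isopropylmagnesium chloride CC(C)[Mg]Cl
Why: Lanthanide-assisted Grignard 1,2-addition, in which LaCl3·2LiCl activates the carbonyl group and damps the basicity and β-hydride transfer of iPrMgCl on this enolisable cyclopentanone, the first equivalent only deprotonates the C6 hydroxyl, and the nucleophile enters C4 from the ring face opposite to the C5 side chain, so that the C4 hydroxyl ends cis to C6 and C4 is set as (R).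

Step 6
Reactants: 12 (1R,2S,3R)-3-allyl-2-[(1R)-1-hydroxybut-2-yn-1-yl]-3-methyl-1-(propan-2-yl)cyclopentan-1-ol
Product: 14 (1R,2S,3R)-3-allyl-2-[(1R,2Z)-1-hydroxy-3-iodobut-2-en-1-yl]-3-methyl-1-(propan-2-yl)cyclopentan-1-ol, via cyclic alkenylalanate 13 (not isolated)
Conditions: NaAlH2(OCH2CH2OMe)2 (4 equiv), THF, 0 °C to rt; then I2 (excess), THF, −78 °C; aq. Na2S2O3, aq. potassium sodium tartrate
Reagents that add atoms: iodine [I][I]
Why: Hydroxyl-directed anti hydroalumination of a propargylic alcohol followed by iodinolysis, in which the C6 alkoxide holds aluminium so that it ends on the distal alkyne carbon C8 in a five-membered ring while hydride reaches C7 from the opposite side, and iodine replaces aluminium with retention, which fixes the Z geometry (C6 and iodine cis) without touching the isolated allyl group or any stereocentre.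

Step 7
Reactants: 14 (1R,2S,3R)-3-allyl-2-[(1R,2Z)-1-hydroxy-3-iodobut-2-en-1-yl]-3-methyl-1-(propan-2-yl)cyclopentan-1-ol
Product: 15 (1R,2S,3R)-3-allyl-2-[(1R,2Z)-1-(tert-butyldimethylsilyloxy)-3-iodobut-2-en-1-yl]-3-methyl-1-(propan-2-yl)cyclopentan-1-ol
Conditions: TBSOTf (1.1 equiv), 2,6-lutidine, CH2Cl2, −78 °C
Reagents that add atoms: tert-butyldimethylsilyl triflate CC(C)(C)[Si](C)(C)OS(=O)(=O)C(F)(F)F
Why: Silyl triflate silylation under kinetic control, in which one equivalent of reagent at low temperature takes the secondary allylic C6 hydroxyl and leaves the tertiary, isopropyl-flanked C4 hydroxyl untouched, with no change at any stereocentre.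

Step 8
Reactants: 15 (1R,2S,3R)-3-allyl-2-[(1R,2Z)-1-(tert-butyldimethylsilyloxy)-3-iodobut-2-en-1-yl]-3-methyl-1-(propan-2-yl)cyclopentan-1-ol
Product: 16 [(1R,2S,3R)-3-allyl-2-[(1R,2Z)-1-(tert-butyldimethylsilyloxy)-3-iodobut-2-en-1-yl]-3-methyl-1-(propan-2-yl)cyclopentyl]oxy(triethyl)silane
Conditions: TESOTf (3 equiv), 2,6-lutidine, CH2Cl2, 0 °C to rt
Reagents that add atoms: triethylsilyl triflate CC[Si](CC)(CC)OS(=O)(=O)C(F)(F)F
Why: Silylation of a hindered tertiary alcohol by the small and highly reactive triethylsilyl triflate, which removes the last acidic proton close to C8 before the organochromium step and creates no stereocentre.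

Step 9
Reactants: 16 [(1R,2S,3R)-3-allyl-2-[(1R,2Z)-1-(tert-butyldimethylsilyloxy)-3-iodobut-2-en-1-yl]-3-methyl-1-(propan-2-yl)cyclopentyl]oxy(triethyl)silane
Product: 18 2-[(1R,2S,3R)-2-[(1R,2Z)-1-(tert-butyldimethylsilyloxy)-3-iodobut-2-en-1-yl]-1-methyl-3-(propan-2-yl)-3-(triethylsilyloxy)cyclopentyl]acetaldehyde, via vicinal diol 17 (not isolated)
Conditions: OsO4 (2 mol %), NaIO4 (4 equiv), 2,6-lutidine (2 equiv), 1,4-dioxane/H2O 3:1, rt
Reagents that add atoms: osmium tetroxide O=[Os](=O)(=O)=O; sodium periodate [Na+].[O-]I(=O)(=O)=O (terminal source of the aldehyde oxygen, relayed through osmium)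
Why: Lemieux–Johnson cleavage in its lutidine-buffered form, in which OsO4 picks the unhindered monosubstituted alkene over the iodine-deactivated trisubstituted C7=C8 bond, the buffer spares the silyl ethers, and periodate fission of the glycol with loss of the terminal carbon unmasks the C9 aldehyde without touching any stereocentre of the product.

Step 10
Reactants: 18 2-[(1R,2S,3R)-2-[(1R,2Z)-1-(tert-butyldimethylsilyloxy)-3-iodobut-2-en-1-yl]-1-methyl-3-(propan-2-yl)-3-(triethylsilyloxy)cyclopentyl]acetaldehyde
Product: 21 (1R,3aR,5S,8S,8aS)-8-(tert-butyldimethylsilyloxy)-3a,6-dimethyl-1-(propan-2-yl)-1-(triethylsilyloxy)-1,2,3,3a,4,5,8,8a-octahydroazulen-5-ol, via alkenylchromium dichloride 19 (not isolated), via chromium alkoxide 20 (not isolated)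
Conditions: CrCl2 (8 equiv), NiCl2 (2 mol % of CrCl2), degassed DMSO, rt, 18 added by syringe pump to 0.003 M; then H2O
Reagents that add atoms: none
Why: This is the Nozaki–Hiyama–Kishi reaction in its established intramolecular form for iodoalkene aldehydes: CrCl2 reduces NiCl2 to zerovalent nickel, which inserts into the C8–I bond with retention of the Z geometry, the alkenyl group passes to trivalent chromium to give 19, and this mild non-basic nucleophile adds to the C9 aldehyde to give alkoxide 20. Ring B closes by a 7-exo-trig addition that forms C8–C9 and leaves the Z alkene C7=C8 inside the new ring. The only new stereocentre, C9, is set in a trans-fused chair-like cycloheptene transition state in which the C1–C2 and C5–C4 bonds and the C6 silyloxy group are equatorial and the angular methyl is axial, so the chromium-bound aldehyde oxygen takes the pseudo-equatorial site to avoid a 1,3-diaxial contact with that methyl and C9–O ends cis to C6–O (5S). The step needs attack on the aldehyde only, no enolisation at C10, no loss of alkene geometry and cyclisation in preference to oligomerisation. The first three follow from the low basicity and aldehyde preference of alkenylchromium reagents and from the silyl caps on both hydroxyls, which remove every proton source near C8. The last is secured by slow addition at high dilution, by the Z alkene that holds C6 and the C8–chromium bond cis, and by the two trans pseudo-equatorial arms of ring A, which the quaternary C1 presses together.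

Step 11
Reactants: 21 (1R,3aR,5S,8S,8aS)-8-(tert-butyldimethylsilyloxy)-3a,6-dimethyl-1-(propan-2-yl)-1-(triethylsilyloxy)-1,2,3,3a,4,5,8,8a-octahydroazulen-5-ol
Product: 22 (1R,3aR,5S,8S,8aS)-8-(tert-butyldimethylsilyloxy)-3a,6-dimethyl-1-(propan-2-yl)-1-(triethylsilyloxy)-1,2,3,3a,4,5,8,8a-octahydroazulen-5-yl acetate
Conditions: Ac2O, DMAP (cat.), pyridine, CH2Cl2, 0 °C to rt
Reagents that add atoms: acetic anhydride CC(=O)OC(C)=O
Why: DMAP-catalysed acetylation of the only free hydroxyl group, that on C9, with retention because the C9–O bond stays intact and both other oxygens are silylated.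

Step 12
Reactants: 22 (1R,3aR,5S,8S,8aS)-8-(tert-butyldimethylsilyloxy)-3a,6-dimethyl-1-(propan-2-yl)-1-(triethylsilyloxy)-1,2,3,3a,4,5,8,8a-octahydroazulen-5-yl acetate
Product: 23 (1R,3aR,5S,8S,8aS)-1,8-dihydroxy-3a,6-dimethyl-1-(propan-2-yl)-1,2,3,3a,4,5,8,8a-octahydroazulen-5-yl acetate
Conditions: HF·pyridine, excess pyridine, THF, 0 °C to rt (polypropylene vessel)
Reagents that add atoms: none
Why: Fluoride-mediated desilylation with buffered HF·pyridine cleaves the secondary tert-butyldimethylsilyl and the tertiary triethylsilyl ether in one operation, and its non-basic medium leaves the C9 acetate in place without hydrolysis or migration to the cis C6 hydroxyl; no stereocentre is touched.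

Step 13
Reactants: 24 4-hydroxybenzoic acid
Product: 26 4-(tert-butyldimethylsilyloxy)benzoic acid, via bis-silylated hydroxybenzoate 25 (not isolated)
Conditions: TBSCl (2.5 equiv), imidazole (5 equiv), DMF, rt; then AcOH/THF/H2O 3:1:1, rt
Reagents that add atoms: tert-butyldimethylsilyl chloride CC(C)(C)[Si](C)(C)Cl
Why: Exhaustive silylation with a silyl chloride and imidazole followed by selective solvolysis, which relies on the silyl ester being far more labile to aqueous acetic acid than the aryl silyl ether; no stereocentre is involved.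

Step 14
Reactants: 23 (1R,3aR,5S,8S,8aS)-1,8-dihydroxy-3a,6-dimethyl-1-(propan-2-yl)-1,2,3,3a,4,5,8,8a-octahydroazulen-5-yl acetate; 26 4-(tert-butyldimethylsilyloxy)benzoic acid
Product: 27 (3R,3aS,4S,7S,8aR)-7-acetoxy-3-hydroxy-6,8a-dimethyl-3-(propan-2-yl)-1,2,3,3a,4,7,8,8a-octahydroazulen-4-yl 4-(tert-butyldimethylsilyloxy)benzoate
Conditions: 26 (1.5 equiv), DCC (1.6 equiv), DMAP (0.5 equiv), CH2Cl2, rt
Reagents that add atoms: none
Why: Steglich esterification, in which the DMAP-activated acyl group is taken up by the secondary allylic C6 hydroxyl while the tertiary C4 hydroxyl, flanked by isopropyl, is too hindered to react, and C6 keeps its configuration because its C–O bond is not broken.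

Step 15
Reactants: 27 (3R,3aS,4S,7S,8aR)-7-acetoxy-3-hydroxy-6,8a-dimethyl-3-(propan-2-yl)-1,2,3,3a,4,7,8,8a-octahydroazulen-4-yl 4-(tert-butyldimethylsilyloxy)benzoate
Product: 28 (3R,3aS,4S,7S,8aR)-7-acetoxy-3-hydroxy-6,8a-dimethyl-3-(propan-2-yl)-1,2,3,3a,4,7,8,8a-octahydroazulen-4-yl 4-hydroxybenzoate (CNP0305796.2)
Conditions: Bu4NF/AcOH 1:1 (1.2 equiv), THF, 0 °C
Reagents that add atoms: none
Why: Fluoride cleavage of an aryl silyl ether, which is fast because phenoxide is a good leaving group from silicon, so that acetic acid-buffered Bu4NF at 0 °C should free the phenol without hydrolysis, migration or elimination of the two allylic esters and without change at any stereocentre.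

**Compound list**
1 | 3-ethoxycyclopent-2-en-1-one | CCOC1=CC(=O)CC1 | starting material
2 | allylmagnesium bromide | C=CC[Mg]Br | starting material
3 | 1-allyl-3-ethoxycyclopent-2-en-1-ol (racemic) | CCOC1=CC(O)(CC=C)CC1 | intermediate
4 | 3-allylcyclopent-2-en-1-one | C=CCC1=CC(=O)CC1 | intermediate
5 | dimethylaluminium enolate, [(3R)-3-allyl-3-methylcyclopent-1-en-1-yl]oxy(dimethyl)alumane | C=CC[C@@]1(C)CCC(O[Al](C)C)=C1 | intermediate
6 | [(3R)-3-allyl-3-methylcyclopent-1-en-1-yl]oxy(trimethyl)silane | C=CC[C@@]1(C)CCC(O[Si](C)(C)C)=C1 | intermediate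
7 | but-2-yn-1-ol | CC#CCO | starting material
8 | but-2-ynal | CC#CC=O | intermediate
9 | dibutylboron enolate, [(3R)-3-allyl-3-methylcyclopent-1-en-1-yl]oxy(dibutyl)borane | C=CC[C@@]1(C)CCC(OB(CCCC)CCCC)=C1 | intermediate
10 | dibutylboron aldolate, O-dibutylboryl derivative of 11 | C=CC[C@@]1(C)CCC(=O)[C@@H]1[C@@H](OB(CCCC)CCCC)C#CC | intermediate
11 | (2S,3R)-3-allyl-2-[(1R)-1-hydroxybut-2-yn-1-yl]-3-methylcyclopentan-1-one | C=CC[C@@]1(C)CCC(=O)[C@@H]1[C@@H](O)C#CC | intermediate
12 | (1R,2S,3R)-3-allyl-2-[(1R)-1-hydroxybut-2-yn-1-yl]-3-methyl-1-(propan-2-yl)cyclopentan-1-ol | C=CC[C@@]1(C)CC[C@@](O)(C(C)C)[C@@H]1[C@@H](O)C#CC | intermediate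
13 | cyclic alkenylalanate, sodium 2,2-bis(2-methoxyethoxy)-3-methyl-2,5-dihydro-1,2-oxaaluminol-2-uide carried at its C5 by the cyclopentane (C4 oxygen drawn protonated) | C=CC[C@@]1(C)CC[C@@](O)(C(C)C)[C@@H]1[C@H]1O[Al-](OCCOC)(OCCOC)C(C)=C1.[Na+] | intermediate
14 | (1R,2S,3R)-3-allyl-2-[(1R,2Z)-1-hydroxy-3-iodobut-2-en-1-yl]-3-methyl-1-(propan-2-yl)cyclopentan-1-ol | C=CC[C@@]1(C)CC[C@@](O)(C(C)C)[C@@H]1[C@@H](O)/C=C(\I)C | intermediate
15 | (1R,2S,3R)-3-allyl-2-[(1R,2Z)-1-(tert-butyldimethylsilyloxy)-3-iodobut-2-en-1-yl]-3-methyl-1-(propan-2-yl)cyclopentan-1-ol | C=CC[C@@]1(C)CC[C@@](O)(C(C)C)[C@@H]1[C@@H](O[Si](C)(C)C(C)(C)C)/C=C(\I)C | intermediate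
16 | [(1R,2S,3R)-3-allyl-2-[(1R,2Z)-1-(tert-butyldimethylsilyloxy)-3-iodobut-2-en-1-yl]-3-methyl-1-(propan-2-yl)cyclopentyl]oxy(triethyl)silane | C=CC[C@@]1(C)CC[C@@](O[Si](CC)(CC)CC)(C(C)C)[C@@H]1[C@@H](O[Si](C)(C)C(C)(C)C)/C=C(\I)C | intermediate
17 | vicinal diol, 3-[(1R,2S,3R)-2-[(1R,2Z)-1-(tert-butyldimethylsilyloxy)-3-iodobut-2-en-1-yl]-1-methyl-3-(propan-2-yl)-3-(triethylsilyloxy)cyclopentyl]propane-1,2-diol (both carbinol epimers) | OCC(O)C[C@@]1(C)CC[C@@](O[Si](CC)(CC)CC)(C(C)C)[C@@H]1[C@@H](O[Si](C)(C)C(C)(C)C)/C=C(\I)C | intermediate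
18 | 2-[(1R,2S,3R)-2-[(1R,2Z)-1-(tert-butyldimethylsilyloxy)-3-iodobut-2-en-1-yl]-1-methyl-3-(propan-2-yl)-3-(triethylsilyloxy)cyclopentyl]acetaldehyde | O=CC[C@@]1(C)CC[C@@](O[Si](CC)(CC)CC)(C(C)C)[C@@H]1[C@@H](O[Si](C)(C)C(C)(C)C)/C=C(\I)C | intermediate
19 | alkenylchromium dichloride, 18 with CrCl2 in place of iodine at C8 (Z) | O=CC[C@@]1(C)CC[C@@](O[Si](CC)(CC)CC)(C(C)C)[C@@H]1[C@@H](O[Si](C)(C)C(C)(C)C)/C=C(\[Cr](Cl)Cl)C | intermediate
20 | chromium alkoxide, O-dichlorochromium derivative of 21 | Cl[Cr](Cl)O[C@H]1C[C@@]2(C)CC[C@@](O[Si](CC)(CC)CC)(C(C)C)[C@@H]2[C@@H](O[Si](C)(C)C(C)(C)C)C=C1C | intermediate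
21 | (1R,3aR,5S,8S,8aS)-8-(tert-butyldimethylsilyloxy)-3a,6-dimethyl-1-(propan-2-yl)-1-(triethylsilyloxy)-1,2,3,3a,4,5,8,8a-octahydroazulen-5-ol | O[C@H]1C[C@@]2(C)CC[C@@](O[Si](CC)(CC)CC)(C(C)C)[C@@H]2[C@@H](O[Si](C)(C)C(C)(C)C)C=C1C | intermediate
22 | (1R,3aR,5S,8S,8aS)-8-(tert-butyldimethylsilyloxy)-3a,6-dimethyl-1-(propan-2-yl)-1-(triethylsilyloxy)-1,2,3,3a,4,5,8,8a-octahydroazulen-5-yl acetate | CC(=O)O[C@H]1C[C@@]2(C)CC[C@@](O[Si](CC)(CC)CC)(C(C)C)[C@@H]2[C@@H](O[Si](C)(C)C(C)(C)C)C=C1C | intermediate
23 | (1R,3aR,5S,8S,8aS)-1,8-dihydroxy-3a,6-dimethyl-1-(propan-2-yl)-1,2,3,3a,4,5,8,8a-octahydroazulen-5-yl acetate | CC(=O)O[C@H]1C[C@@]2(C)CC[C@@](O)(C(C)C)[C@@H]2[C@@H](O)C=C1C | intermediate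
24 | 4-hydroxybenzoic acid | OC(=O)c1ccc(O)cc1 | starting material
25 | bis-silylated hydroxybenzoate, tert-butyldimethylsilyl 4-(tert-butyldimethylsilyloxy)benzoate | CC(C)(C)[Si](C)(C)Oc1ccc(cc1)C(=O)O[Si](C)(C)C(C)(C)C | intermediate
26 | 4-(tert-butyldimethylsilyloxy)benzoic acid | CC(C)(C)[Si](C)(C)Oc1ccc(cc1)C(=O)O | intermediate
27 | (3R,3aS,4S,7S,8aR)-7-acetoxy-3-hydroxy-6,8a-dimethyl-3-(propan-2-yl)-1,2,3,3a,4,7,8,8a-octahydroazulen-4-yl 4-(tert-butyldimethylsilyloxy)benzoate | CC(=O)O[C@H]1C[C@@]2(C)CC[C@@](O)(C(C)C)[C@@H]2[C@@H](OC(=O)c2ccc(O[Si](C)(C)C(C)(C)C)cc2)C=C1C | intermediate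
28 | (3R,3aS,4S,7S,8aR)-7-acetoxy-3-hydroxy-6,8a-dimethyl-3-(propan-2-yl)-1,2,3,3a,4,7,8,8a-octahydroazulen-4-yl 4-hydroxybenzoate | CC(=O)O[C@H]1C[C@@]2(C)CC[C@@](O)(C(C)C)[C@@H]2[C@@H](OC(=O)c2ccc(O)cc2)C=C1C | target

**Total step count:** 15
**Longest linear sequence:** 13 steps (1, 2, 4–12, 14, 15)

**Three steps most likely to fail**

**Step 10 (key step).**
- What may go wrong: allylic strain against the C8 methyl works against the pseudo-equatorial placement of the chromium-bound oxygen. The aldehyde may then be attacked through the conformer with that oxygen pseudo-axial, and facial selectivity at C9 would be poor or inverted.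
- Fallback: it sets out from 18. The cyclisation is run as described and the C9-epimeric alcohol F1 is separated. Instead of acylation with retention, it is submitted to a Mitsunobu reaction with acetic acid (PPh3, diisopropyl azodicarboxylate, toluene, 0 °C).
- In that reaction acetate displaces the pseudo-axial oxyphosphonium group from the open face opposite to the angular methyl, with inversion. The route is rejoined at 22, so both C9 epimers converge on the same acetate.
- Oxidation to the C9 enone followed by hydride reduction is not used as the corrective. The axial angular methyl, 1,3 to the carbonyl, would steer hydride to the opposite face and rebuild the unwanted epimer.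

**Step 4.**
- What may go wrong: the slim alkynyl group pays little for an axial place in the chair, so anti/syn discrimination at C6 may erode. Discrimination of the two enolate faces by methyl against allyl may also be incomplete. C5 epimers are removed by chromatography at 11.
- Fallback: C6 is set by reagent control rather than in the aldol. It sets out from 11, taken on together with the C6-epimeric aldol F2. Step 5 then gives 12 and the C6-epimeric diol F3.
- MnO2 in CH2Cl2 oxidises the propargylic alcohol of both to the single ynone F4, which is kept under neutral conditions. Asymmetric transfer hydrogenation with Ru[(R,R)-TsNCH(Ph)CH(Ph)NH](p-cymene) in iPrOH at rt should then deliver the (R)-propargylic alcohol, by analogy with simple alkyl alkynyl ketones, whatever the neighbouring stereocentres. This comes back to the route at 12.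

**Step 5.**
- What may go wrong: retro-aldol cleavage of the metal aldolate, enolisation of the ketone, or β-hydride reduction may occur in place of addition.
- Fallback: it sets out from 11. The C6 hydroxyl is masked (TESCl, imidazole, CH2Cl2) to give the triethylsilyl ether F5, which cannot fragment.
- The less basic organocerium reagent from iPrLi and CeCl3 (THF, −78 °C) adds anti to the now bulkier side chain to give the tertiary alcohol F6. AcOH/THF/H2O then removes the secondary silyl ether, and the route is rejoined at 12.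

**Further compounds**
F1 | step 10 | (1R,3aR,5R,8S,8aS)-8-(tert-butyldimethylsilyloxy)-3a,6-dimethyl-1-(propan-2-yl)-1-(triethylsilyloxy)-1,2,3,3a,4,5,8,8a-octahydroazulen-5-ol | O[C@@H]1C[C@@]2(C)CC[C@@](O[Si](CC)(CC)CC)(C(C)C)[C@@H]2[C@@H](O[Si](C)(C)C(C)(C)C)C=C1C
F2 | step 4 | (2S,3R)-3-allyl-2-[(1S)-1-hydroxybut-2-yn-1-yl]-3-methylcyclopentan-1-one | C=CC[C@@]1(C)CCC(=O)[C@@H]1[C@H](O)C#CC
F3 | step 4 | (1R,2S,3R)-3-allyl-2-[(1S)-1-hydroxybut-2-yn-1-yl]-3-methyl-1-(propan-2-yl)cyclopentan-1-ol | C=CC[C@@]1(C)CC[C@@](O)(C(C)C)[C@@H]1[C@H](O)C#CC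
F4 | step 4 | 1-[(1R,2R,5R)-5-allyl-2-hydroxy-5-methyl-2-(propan-2-yl)cyclopentyl]but-2-yn-1-one | C=CC[C@@]1(C)CC[C@@](O)(C(C)C)[C@@H]1C(=O)C#CC
F5 | step 5 | (2S,3R)-3-allyl-3-methyl-2-[(1R)-1-(triethylsilyloxy)but-2-yn-1-yl]cyclopentan-1-one | C=CC[C@@]1(C)CCC(=O)[C@@H]1[C@@H](O[Si](CC)(CC)CC)C#CC
F6 | step 5 | (1R,2S,3R)-3-allyl-3-methyl-1-(propan-2-yl)-2-[(1R)-1-(triethylsilyloxy)but-2-yn-1-yl]cyclopentan-1-ol | C=CC[C@@]1(C)CC[C@@](O)(C(C)C)[C@@H]1[C@@H](O[Si](CC)(CC)CC)C#CC
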